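**Retrosynthetic overview**

- The route rests on ring A of the target: a benzene ring with hydroxyl oxygens on C2', C4' and C6', and the acyl carbon C1 of the undecanone chain on C1', between two of those oxygens.
- The three phenols are unmasked last from two methyl ethers and one ethyl ether. The C1 ketone comes from oxidation of the electron-rich benzylic CH2 of a 2-alkyl-1,3,5-trialkoxybenzene.
- Ring A (the only ring formed) is built in one operation from 3-ethoxycyclobutenone and a 1-siloxyalkyne. The alkyne supplies C1' (with the whole C11 chain) and C2'; the cyclobutenone supplies C3', C4' (OEt), C5' and C6' (OH).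
- The siloxyalkyne comes from 11-phenylundecanoic acid by reduction, bromination, acetylide alkylation and oxidation of the alkynide to the ynolate with O-silylation. The cyclobutenone comes from ethoxyacetylene and ketene.

Key step: step 6

Remark on the chemistry: the target has no stereocentre. The stereocentres of the transient compounds 14 and 20 form racemic and are destroyed in the same flask. Compounds 1, 4, 9 (as its hexane solution) and 10 are taken as commercial.

**Route**

Step 1
Reactants: 1 11-phenylundecanoic acid
Product: 2 11-phenylundecan-1-ol
Conditions: LiAlH4, THF, 0 °C → 65 °C; aqueous work-up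
Reagents that add atoms: none
Why: Hydride reduction of a carboxylic acid with LiAlH4 should give the primary alcohol, the phenyl ring and the saturated chain being inert.

Step 2
Reactants: 2 11-phenylundecan-1-ol
Product: 3 (11-bromoundecyl)benzene
Conditions: CBr4, PPh3, CH2Cl2, 0 °C → rt
Reagents that add atoms: carbon tetrabromide, BrC(Br)(Br)Br
Why: In the Appel reaction the alkoxyphosphonium ion of an unhindered primary alcohol should be displaced cleanly by bromide (SN2).

Step 3
Reactants: 3 (11-bromoundecyl)benzene; 4 lithium acetylide–ethylenediamine complex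
Product: 5 13-phenyltridec-1-yne
Conditions: DMSO, 15 °C → rt
Reagents that add atoms: none
Why: SN2 alkylation of lithium acetylide by a primary bromide in DMSO should add the two alkyne carbons without elimination or dialkylation.

Step 4
Reactants: 5 13-phenyltridec-1-yne
Product: 8 triisopropyl[(13-phenyltridec-1-yn-1-yl)oxy]silane, via lithium alkynide 6 (not isolated), via lithium ynolate 7 (not isolated)
Conditions: n-BuLi, THF, −78 °C; LiOOtBu (from t-BuOOH, LiHMDS, THF, −78 °C), −78 → 0 °C; then TIPSOTf, −78 °C → rt; chromatography on Et3N-deactivated silica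
Reagents that add atoms: tert-butyl hydroperoxide, CC(C)(C)OO; triisopropylsilyl trifluoromethanesulfonate, CC(C)[Si](OS(=O)(=O)C(F)(F)F)(C(C)C)C(C)C
Why: In the Julia ynolate synthesis the alkynide attacks the lithium-bearing oxygen of the peroxide with loss of tert-butoxide, and the hard, bulky silyl triflate should then silylate the ynolate on oxygen and not on carbon.

Step 5
Reactants: 9 ethoxyacetylene; 10 acetyl chloride
Product: 12 3-ethoxycyclobut-2-en-1-one, via ketene 11 (not isolated)
Conditions: Et3N, Et2O, slow addition of 10, 0 °C → rt
Reagents that add atoms: none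
Why: Ketene formed by dehydrochlorination should undergo a regioselective (2+2) cycloaddition with the ynol ether, whose CH carbon attacks the ketene carbonyl carbon, and slow addition keeps the ketene concentration low so that dimerisation is held back.

Step 6
Reactants: 8 triisopropyl[(13-phenyltridec-1-yn-1-yl)oxy]silane; 12 3-ethoxycyclobut-2-en-1-one
Product: 17 5-ethoxy-2-(11-phenylundecyl)-3-[(triisopropylsilyl)oxy]phenol, via 3-ethoxy vinylketene 13 (not isolated), via 4-vinylcyclobutenone 14 (not isolated), via dienylketene 15 (not isolated), via cyclohexadienone 16 (not isolated)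
Conditions: toluene, argon, 80 °C then 110 °C, slow addition of 12 (1.5 equiv) to 8
Reagents that add atoms: none
Why: Four-electron conrotatory opening of 12 gives vinylketene 13, and the alkyne carbon of 8 remote from oxygen adds to the ketene carbonyl carbon in a (2+2) cycloaddition to give 14. A second, reversible four-electron opening of 14 gives dienylketene 15, of which only the (3E) isomer can close, and six-electron electrocyclisation joins the ketene carbon to the terminal CH2 to give 16, which tautomerises to phenol 17. The closest known reaction is the Danheiser benzannulation of cyclobutenones with trialkylsiloxyalkynes, which gives resorcinol monosilyl ethers. Ring A, the only ring closed, forms by this 6π electrocyclic closure after the two new bonds of the cycloaddition, and no stereocentre remains in the product. The step needs regiocontrol so that the chain lands between the phenol and the siloxy group, and the polarisation of the siloxyalkyne against the electrophilic ketene carbon secures it. Slow addition of 12 keeps the vinylketene dilute, so that cycloaddition should outrun dimerisation and acylation of the product phenol.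

Step 7
Reactants: 17 5-ethoxy-2-(11-phenylundecyl)-3-[(triisopropylsilyl)oxy]phenol
Product: 19 5-ethoxy-1,3-dimethoxy-2-(11-phenylundecyl)benzene, via free resorcinol 18 (not isolated)
Conditions: TBAF, THF, 0 °C; then K2CO3, MeI, DMF, rt → 40 °C
Reagents that add atoms: iodomethane, CI
Why: Fluoride cleaves the aryl silyl ether, and both phenoxides should then be O-methylated by SN2 on iodomethane (Williamson ether synthesis) in the same flask.

Step 8
Reactants: 19 5-ethoxy-1,3-dimethoxy-2-(11-phenylundecyl)benzene
Product: 21 1-(4-ethoxy-2,6-dimethoxyphenyl)-11-phenylundecan-1-one, via benzylic alcohol 20 (not isolated)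
Conditions: DDQ (2.5 equiv), 1,4-dioxane/H2O 9:1, rt
Reagents that add atoms: water, O
Why: In this DDQ benzylic oxidation, hydride abstraction from the CH2 on the trialkoxy ring gives a cation stabilised by three oxygen donors that water captures, and a second oxidation of the electron-rich benzylic alcohol gives the aryl ketone, while the CH2 next to the plain phenyl ring is not activated and should stay untouched.

Step 9
Reactants: 21 1-(4-ethoxy-2,6-dimethoxyphenyl)-11-phenylundecan-1-one
Product: 22 11-phenyl-1-(2,4,6-trihydroxyphenyl)undecan-1-one
Conditions: BBr3 (6 equiv), CH2Cl2, −78 °C → rt; then H2O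
Reagents that add atoms: none
Why: BBr3 cleaves aryl alkyl ethers by boron coordination and bromide attack on the alkyl group, the two ortho methoxy groups being activated by chelation to the ketone and the para ethoxy group following with excess reagent at room temperature.

**Compound list**

1 | 11-phenylundecanoic acid | OC(=O)CCCCCCCCCCc1ccccc1 | starting material
2 | 11-phenylundecan-1-ol | OCCCCCCCCCCCc1ccccc1 | intermediate
3 | (11-bromoundecyl)benzene | BrCCCCCCCCCCCc1ccccc1 | intermediate
4 | lithium acetylide–ethylenediamine complex | [Li+].[C-]#C.NCCN | starting material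
5 | 13-phenyltridec-1-yne | C#CCCCCCCCCCCCc1ccccc1 | intermediate
6 | lithium 13-phenyltridec-1-yn-1-ide | [Li+].[C-]#CCCCCCCCCCCCc1ccccc1 | intermediate
7 | lithium 13-phenyltridec-1-yn-1-olate | [Li+].[O-]C#CCCCCCCCCCCCc1ccccc1 | intermediate
8 | triisopropyl[(13-phenyltridec-1-yn-1-yl)oxy]silane | CC(C)[Si](OC#CCCCCCCCCCCCc1ccccc1)(C(C)C)C(C)C | intermediate
9 | ethoxyacetylene | CCOC#C | starting material
10 | acetyl chloride | CC(=O)Cl | starting material
11 | ketene | C=C=O | intermediate
12 | 3-ethoxycyclobut-2-en-1-one | CCOC1=CC(=O)C1 | intermediate
13 | 3-ethoxybuta-1,3-dien-1-one | CCOC(=C)C=C=O | intermediate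
14 | 4-(1-ethoxyvinyl)-2-(11-phenylundecyl)-3-[(triisopropylsilyl)oxy]cyclobut-2-en-1-one (racemic) | CCOC(=C)C1C(=O)C(CCCCCCCCCCCc2ccccc2)=C1O[Si](C(C)C)(C(C)C)C(C)C | intermediate
15 | (3E)-5-ethoxy-2-(11-phenylundecyl)-3-[(triisopropylsilyl)oxy]hexa-1,3,5-trien-1-one | O=C=C(CCCCCCCCCCCc1ccccc1)/C(O[Si](C(C)C)(C(C)C)C(C)C)=C\C(OCC)=C | intermediate
16 | 5-ethoxy-2-(11-phenylundecyl)-3-[(triisopropylsilyl)oxy]cyclohexa-2,4-dien-1-one | CCOC1=CC(O[Si](C(C)C)(C(C)C)C(C)C)=C(CCCCCCCCCCCc2ccccc2)C(=O)C1 | intermediate
17 | 5-ethoxy-2-(11-phenylundecyl)-3-[(triisopropylsilyl)oxy]phenol | CCOc1cc(O)c(CCCCCCCCCCCc2ccccc2)c(O[Si](C(C)C)(C(C)C)C(C)C)c1 | intermediate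
18 | 5-ethoxy-2-(11-phenylundecyl)benzene-1,3-diol | CCOc1cc(O)c(CCCCCCCCCCCc2ccccc2)c(O)c1 | intermediate
19 | 5-ethoxy-1,3-dimethoxy-2-(11-phenylundecyl)benzene | CCOc1cc(OC)c(CCCCCCCCCCCc2ccccc2)c(OC)c1 | intermediate
20 | 1-(4-ethoxy-2,6-dimethoxyphenyl)-11-phenylundecan-1-ol (racemic) | CCOc1cc(OC)c(C(O)CCCCCCCCCCc2ccccc2)c(OC)c1 | intermediate
21 | 1-(4-ethoxy-2,6-dimethoxyphenyl)-11-phenylundecan-1-one | CCOc1cc(OC)c(C(=O)CCCCCCCCCCc2ccccc2)c(OC)c1 | intermediate
22 | 11-phenyl-1-(2,4,6-trihydroxyphenyl)undecan-1-one | O=C(CCCCCCCCCCc1ccccc1)c1c(O)cc(O)cc1O | target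

**Step count**

Total: 9 steps. Longest linear sequence: 8 steps (steps 1–4 and 6–9); step 5 is the one-step branch to the cyclobutenone.

**Steps most likely to fail**

Step 6 (benzannulation). The vinylogous-ester cyclobutenone may open only at temperatures at which the siloxyalkyne isomerises by a 1,3-silyl shift, and the vinylketene may be lost to dimerisation or to acylation of the product phenol. Fallback: give up the ring construction and acylate a preformed ring. The fallback sets out from acid 1 and comes back to the route at target 22. SOCl2 with catalytic DMF should convert 1 into 11-phenylundecanoyl chloride F1. Friedel–Crafts acylation of commercial 1,3,5-trimethoxybenzene with F1 and AlCl3 in CH2Cl2 at 0 °C should give 11-phenyl-1-(2,4,6-trimethoxyphenyl)undecan-1-one F2. BBr3 under the conditions of step 9 should then give 22.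

Step 8 (benzylic oxidation). After hydride abstraction the cation may lose a proton faster than it captures water, which leads to the styrene and its further oxidation, or the arene radical cation may couple through the two free ring positions. Fallback: introduce the oxygen by alkene hydration. The fallback sets out from 19 and comes back to the route at 21. DDQ in anhydrous dioxane should dehydrogenate 19 to (E)-5-ethoxy-1,3-dimethoxy-2-(11-phenylundec-1-en-1-yl)benzene F3. Mukaiyama hydration of F3 (Co(acac)2, PhSiH3, O2, THF) should place the hydroxyl at the benzylic carbon through the benzylic radical and give alcohol 20, here isolated. MnO2 or Dess–Martin periodinane should then oxidise 20 to 21.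

Step 5 (cyclobutenone formation). Dimerisation of ketene and its reaction with the acylammonium salt may outrun the cycloaddition, and the small, acid-sensitive vinylogous ester may be lost on isolation. Fallback: use a ketene that does not dimerise and remove its substituents afterwards. The fallback sets out from 9 and comes back to the route at 12. Dichloroketene F4, made in the flask from trichloroacetyl chloride and Zn–Cu couple in Et2O, should add to 9 to give 4,4-dichloro-3-ethoxycyclobut-2-en-1-one F5. Reductive dechlorination of F5 with Zn, AcOH and TMEDA in EtOH should give 12.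

**Further compounds**

F1 | step 6 | 11-phenylundecanoyl chloride | O=C(Cl)CCCCCCCCCCc1ccccc1
F2 | step 6 | 11-phenyl-1-(2,4,6-trimethoxyphenyl)undecan-1-one | COc1cc(OC)c(C(=O)CCCCCCCCCCc2ccccc2)c(OC)c1
F3 | step 8 | (E)-5-ethoxy-1,3-dimethoxy-2-(11-phenylundec-1-en-1-yl)benzene | CCOc1cc(OC)c(/C=C/CCCCCCCCCc2ccccc2)c(OC)c1
F4 | step 5 | dichloroketene | ClC(Cl)=C=O
F5 | step 5 | 4,4-dichloro-3-ethoxycyclobut-2-en-1-one | CCOC1=CC(=O)C1(Cl)Cl
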